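**Plan**

Core numbering used throughout: 3‑hydroxy‑4a,5‑dimethyl‑4,4a,5,6‑tetrahydronaphthalen‑2(3H)‑one, acyloxy at C6; ring B = C1–C4, C4a, C8a; ring A = C4a–C8, C8a.
Cuts, in retrosynthetic order: the C6–O acyl bond, C3–OH (enolate oxidation), C7=C8 (metathesis, ring A), C8–C8a (vinyl addition to a C8a carbonyl), then C1–C2 and C4–C4a together.
Enabling feature: ring B is a masked cyclohexane‑1,3‑dione. C2 is a ketone and C8a, 1,3 to it through C1, is the β‑carbon of the dienone, so C4a and C1 are the two α‑carbons of a methyl ketone at C8a, and C2–C3–C4 is an acrylate.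
Forward order: acyclic methyl ketone → ring B with the quaternary C4a (Michael–Claisen) → C8a carbonyl exchanged for vinyl → ring A by metathesis → esterification → C3 hydroxylation.
Stereochemistry: C6 is bought with (S)‑but‑3‑ene‑1,2‑diol; C5 comes from an anti cuprate addition next to it; C4a comes from C5 by allylic strain in the key step; C3 comes from attack anti to the angular methyl (also the thermodynamic epimer); the side‑chain carbinol comes from (S)‑2‑methylglycidol.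

Key step: step 6

Remark: metal enolates that differ from a numbered compound only by deprotonation are not numbered separately; ketone 8 is carried as a mixture of C3 epimers because this centre is re‑enolised in step 6.

**Step 1**
Reactants: 1 (S)‑but‑3‑ene‑1,2‑diol
Product: 2 (S)‑3,4‑bis(tert‑butyldimethylsilyloxy)but‑1‑ene
Conditions: TBSCl (2.4 equiv), imidazole, DMF, rt
Reagents that add atoms: tert‑butyldimethylsilyl chloride, CC(C)(C)[Si](C)(C)Cl
Why: standard silylation of both hydroxyls; the bought stereocenter (future C6) is not touched.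

**Step 2**
Reactants: 2 (S)‑3,4‑bis(tert‑butyldimethylsilyloxy)but‑1‑ene
Product: 3 (S)‑2‑(tert‑butyldimethylsilyloxy)but‑3‑en‑1‑ol
Conditions: HF·pyridine, pyridine, THF, 0 °C
Reagents that add atoms: none
Why: selective desilylation, the unhindered primary silyl ether being cleaved much faster than the secondary allylic one.

**Step 3**
Reactants: 3 (S)‑2‑(tert‑butyldimethylsilyloxy)but‑3‑en‑1‑ol
Product: 4 (S)‑2‑(tert‑butyldimethylsilyloxy)but‑3‑enal
Conditions: Dess–Martin periodinane, NaHCO3, CH2Cl2, 0 °C; used crude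
Reagents that add atoms: none
Why: buffered Dess–Martin oxidation of the primary alcohol under neutral conditions should avoid epimerisation or conjugation of the α‑silyloxy β,γ‑unsaturated aldehyde.

**Step 4**
Reactants: 4 (S)‑2‑(tert‑butyldimethylsilyloxy)but‑3‑enal; 5 1‑(triphenylphosphoranylidene)propan‑2‑one
Product: 6 (S,E)‑5‑(tert‑butyldimethylsilyloxy)hepta‑3,6‑dien‑2‑one
Conditions: CH2Cl2, rt
Reagents that add atoms: none
Why: Wittig olefination with a ketone‑stabilised ylide should give the (E)‑enone under nearly neutral conditions that spare the α‑stereocenter.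

**Step 5**
Reactants: 6 (S,E)‑5‑(tert‑butyldimethylsilyloxy)hepta‑3,6‑dien‑2‑one
Product: 8 (4R,5S)‑5‑(tert‑butyldimethylsilyloxy)‑3,4‑dimethylhept‑6‑en‑2‑one (C3 epimers), via lithium enolate 7 (not isolated)
Conditions: Me2CuLi, Et2O/THF, −78 °C; then MeI, DMPU, −40 → 0 °C
Reagents that add atoms: lithium dimethylcuprate, [Li+].C[Cu-]C; iodomethane, CI
Why: cuprate conjugate addition to the (E)‑γ‑silyloxy enone should occur anti to the γ‑oxygen (modified Felkin–Anh model) and set C4 (future C5), and the regiodefined enolate is methylated in the same flask (tandem conjugate addition–enolate alkylation) at C3, whose configuration does not matter.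

**Step 6**
Reactants: 8 (4R,5S)‑5‑(tert‑butyldimethylsilyloxy)‑3,4‑dimethylhept‑6‑en‑2‑one; 9 methyl acrylate
Product: 11 (4R)‑4‑[(2R,3S)‑3‑(tert‑butyldimethylsilyloxy)pent‑4‑en‑2‑yl]‑4‑methylcyclohexane‑1,3‑dione, via Michael adduct keto ester 10 (not isolated)
Conditions: KOtBu (1.3 equiv), THF, 0 °C → rt; then 1 M aq HCl to pH 4, 0 °C
Reagents that add atoms: none
Why: tert‑butoxide equilibrates the enolates of 8, the more substituted C3 enolate adds to methyl acrylate (Michael addition, forming C4–C4a), adduct 10 re‑enolises at the acetyl methyl and attacks the ester (Claisen condensation, forming C1–C2), and deprotonation of the resulting 1,3‑dione drives the sequence. The closest known reaction type is the consecutive Michael–Claisen synthesis of 4,4‑disubstituted cyclohexane‑1,3‑diones from isopropyl methyl ketone and acrylates. Ring B closes by a 6‑(enolendo)‑exo‑trig acyl substitution. The new quaternary stereocenter C4a is controlled by the adjacent C5 stereocenter: the C5–H bond eclipses the enolate double bond (allylic 1,3‑strain) and the acrylate should enter anti to the bulky silyloxyallyl group, which places the two methyl groups cis in the later ring A. The step needs regioselectivity for C3 over the methyl carbon, secured because only the C3 adduct can close to an enolisable and therefore stabilised dione, and it needs facial selectivity, secured by the size difference between methyl and the silyloxyallyl group at C5. Both C3 epimers of 8 converge on the same enolate.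

**Step 7**
Reactants: 11 (4R)‑4‑[(2R,3S)‑3‑(tert‑butyldimethylsilyloxy)pent‑4‑en‑2‑yl]‑4‑methylcyclohexane‑1,3‑dione
Product: 12 (6R)‑6‑[(2R,3S)‑3‑(tert‑butyldimethylsilyloxy)pent‑4‑en‑2‑yl]‑3‑methoxy‑6‑methylcyclohex‑2‑en‑1‑one
Conditions: Me2SO4, K2CO3, acetone, rt
Reagents that add atoms: dimethyl sulfate, COS(=O)(=O)OC
Why: O‑alkylation of the dionate should occur at the oxygen remote from the quaternary carbon, giving the vinylogous ester whose free carbonyl is the future C8a.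

**Step 8**
Reactants: 12 (6R)‑6‑[(2R,3S)‑3‑(tert‑butyldimethylsilyloxy)pent‑4‑en‑2‑yl]‑3‑methoxy‑6‑methylcyclohex‑2‑en‑1‑one
Product: 14 (4R)‑4‑[(2R,3S)‑3‑(tert‑butyldimethylsilyloxy)pent‑4‑en‑2‑yl]‑4‑methyl‑3‑vinylcyclohex‑2‑en‑1‑one, via tertiary carbinol 13 (not isolated)
Conditions: CH2=CHMgBr, CeCl3, THF, −78 → 0 °C; then 1 M aq HCl, THF, 0 °C
Reagents that add atoms: vinylmagnesium bromide, C=C[Mg]Br; water, O
Why: Stork–Danheiser sequence, in which 1,2‑addition of the vinylcerium reagent to the non‑enolisable vinylogous ester carbonyl and acid hydrolysis with allylic transposition should give the 3‑vinyl enone, forming C8–C8a and placing the ketone at C2.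

**Step 9**
Reactants: 14 (4R)‑4‑[(2R,3S)‑3‑(tert‑butyldimethylsilyloxy)pent‑4‑en‑2‑yl]‑4‑methyl‑3‑vinylcyclohex‑2‑en‑1‑one
Product: 15 (4aR,5R,6S)‑6‑(tert‑butyldimethylsilyloxy)‑4a,5‑dimethyl‑4,4a,5,6‑tetrahydronaphthalen‑2(3H)‑one
Conditions: second‑generation Grubbs catalyst (5 mol %), CH2Cl2, 40 °C
Reagents that add atoms: none
Why: ring‑closing metathesis of the two terminal vinyl groups should close the six‑membered ring A and form the cis C7=C8 bond of the linear dienone, driven by loss of ethylene.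

**Step 10**
Reactants: 15 (4aR,5R,6S)‑6‑(tert‑butyldimethylsilyloxy)‑4a,5‑dimethyl‑4,4a,5,6‑tetrahydronaphthalen‑2(3H)‑one
Product: 16 (4aR,5R,6S)‑6‑hydroxy‑4a,5‑dimethyl‑4,4a,5,6‑tetrahydronaphthalen‑2(3H)‑one
Conditions: HF·pyridine, pyridine, THF, 0 °C → rt
Reagents that add atoms: none
Why: fluoride cleavage of the silyl ether under buffered, non‑basic conditions that should leave the dienone untouched.

**Step 11**
Reactants: 17 (S)‑2‑methylglycidol
Product: 18 (R)‑2‑methylbutane‑1,2‑diol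
Conditions: CH3MgBr (3 equiv), CuI (10 mol %), THF, −30 → 0 °C; sat. aq NH4Cl
Reagents that add atoms: methylmagnesium bromide, C[Mg]Br
Why: copper‑catalysed Grignard opening of the 2,2‑disubstituted epoxide at its CH2 carbon; the tertiary stereocenter is not involved and keeps its configuration (the descriptor changes only through the priorities).

**Step 12**
Reactants: 18 (R)‑2‑methylbutane‑1,2‑diol
Product: 19 (R)‑2‑methyl‑1,2‑bis(triethylsilyloxy)butane
Conditions: TESOTf (2.5 equiv), 2,6‑lutidine, CH2Cl2, −78 → 0 °C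
Reagents that add atoms: triethylsilyl trifluoromethanesulfonate, CC[Si](CC)(CC)OS(=O)(=O)C(F)(F)F
Why: silyl triflate with a hindered base silylates the tertiary as well as the primary hydroxyl.

**Step 13**
Reactants: 19 (R)‑2‑methyl‑1,2‑bis(triethylsilyloxy)butane
Product: 20 (R)‑2‑methyl‑2‑(triethylsilyloxy)butanal
Conditions: (COCl)2, DMSO, CH2Cl2, −78 → −30 °C; then Et3N
Reagents that add atoms: none
Why: Swern conditions convert a primary triethylsilyl ether directly into the aldehyde while the tertiary silyl ether stays, and the quaternary α‑carbon cannot epimerise.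

**Step 14**
Reactants: 20 (R)‑2‑methyl‑2‑(triethylsilyloxy)butanal; 21 triethyl 4‑phosphonocrotonate
Product: 22 ethyl (2E,4E,6R)‑6‑methyl‑6‑(triethylsilyloxy)octa‑2,4‑dienoate
Conditions: LiN(SiMe3)2, THF, −78 → 0 °C
Reagents that add atoms: none
Why: vinylogous Horner–Wadsworth–Emmons olefination should give the (2E,4E)‑dienoate, the hindered α‑branched aldehyde favouring the E alkene.

**Step 15**
Reactants: 22 ethyl (2E,4E,6R)‑6‑methyl‑6‑(triethylsilyloxy)octa‑2,4‑dienoate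
Product: 23 (2E,4E,6R)‑6‑methyl‑6‑(triethylsilyloxy)octa‑2,4‑dienoic acid
Conditions: LiOH, THF/MeOH/H2O, rt; then 1 M aq HCl to pH 4, 0 °C
Reagents that add atoms: lithium hydroxide, [Li+].[OH-]
Why: saponification of the ethyl ester, which the tertiary triethylsilyl ether should survive.

**Step 16**
Reactants: 16 (4aR,5R,6S)‑6‑hydroxy‑4a,5‑dimethyl‑4,4a,5,6‑tetrahydronaphthalen‑2(3H)‑one; 23 (2E,4E,6R)‑6‑methyl‑6‑(triethylsilyloxy)octa‑2,4‑dienoic acid
Product: 24 (1R,2S,8aR)‑1,8a‑dimethyl‑6‑oxo‑1,2,6,7,8,8a‑hexahydronaphthalen‑2‑yl (2E,4E,6R)‑6‑methyl‑6‑(triethylsilyloxy)octa‑2,4‑dienoate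
Conditions: DCC, DMAP (0.3 equiv), CH2Cl2, 0 °C → rt
Reagents that add atoms: none
Why: Steglich esterification acylates the C6 oxygen with retention at carbon, and the acid has no enolisable position.

**Step 17**
Reactants: 24 (1R,2S,8aR)‑1,8a‑dimethyl‑6‑oxo‑1,2,6,7,8,8a‑hexahydronaphthalen‑2‑yl (2E,4E,6R)‑6‑methyl‑6‑(triethylsilyloxy)octa‑2,4‑dienoate
Product: 25 (1R,2S,7R,8aR)‑7‑hydroxy‑1,8a‑dimethyl‑6‑oxo‑1,2,6,7,8,8a‑hexahydronaphthalen‑2‑yl (2E,4E,6R)‑6‑methyl‑6‑(triethylsilyloxy)octa‑2,4‑dienoate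
Conditions: NaN(SiMe3)2, THF, −78 °C; then 2‑(phenylsulfonyl)‑3‑phenyloxaziridine, −78 °C; sat. aq NH4Cl
Reagents that add atoms: 2‑(phenylsulfonyl)‑3‑phenyloxaziridine, O=S(=O)(N1OC1c1ccccc1)c1ccccc1
Why: kinetic deprotonation at C3 gives the cross‑conjugated enolate, and oxygen transfer from the N‑sulfonyloxaziridine should occur anti to the angular C4a methyl group, giving the (3R) equatorial alcohol, which is also the thermodynamically preferred epimer.

**Step 18**
Reactants: 25 (1R,2S,7R,8aR)‑7‑hydroxy‑1,8a‑dimethyl‑6‑oxo‑1,2,6,7,8,8a‑hexahydronaphthalen‑2‑yl (2E,4E,6R)‑6‑methyl‑6‑(triethylsilyloxy)octa‑2,4‑dienoate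
Product: 26 CNP0260852.1
Conditions: HF·pyridine, pyridine, THF, 0 °C
Reagents that add atoms: none
Why: fluoride cleavage of the tertiary triethylsilyl ether under buffered conditions that should spare the allylic ester and the α‑hydroxy ketone.

**Compound list**

1 | (S)‑but‑3‑ene‑1,2‑diol | OC[C@@H](O)C=C | starting material
2 | (S)‑3,4‑bis(tert‑butyldimethylsilyloxy)but‑1‑ene | CC(C)(C)[Si](C)(C)OC[C@@H](O[Si](C)(C)C(C)(C)C)C=C | intermediate
3 | (S)‑2‑(tert‑butyldimethylsilyloxy)but‑3‑en‑1‑ol | OC[C@@H](O[Si](C)(C)C(C)(C)C)C=C | intermediate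
4 | (S)‑2‑(tert‑butyldimethylsilyloxy)but‑3‑enal | O=C[C@@H](O[Si](C)(C)C(C)(C)C)C=C | intermediate
5 | 1‑(triphenylphosphoranylidene)propan‑2‑one | CC(=O)C=P(c1ccccc1)(c1ccccc1)c1ccccc1 | starting material
6 | (S,E)‑5‑(tert‑butyldimethylsilyloxy)hepta‑3,6‑dien‑2‑one | CC(=O)/C=C/[C@@H](O[Si](C)(C)C(C)(C)C)C=C | intermediate
7 | lithium (4R,5S)‑5‑(tert‑butyldimethylsilyloxy)‑4‑methylhepta‑2,6‑dien‑2‑olate | [Li+].CC([O-])=C[C@@H](C)[C@@H](O[Si](C)(C)C(C)(C)C)C=C | intermediate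
8 | (4R,5S)‑5‑(tert‑butyldimethylsilyloxy)‑3,4‑dimethylhept‑6‑en‑2‑one (C3 epimers) | CC(=O)C(C)[C@@H](C)[C@@H](O[Si](C)(C)C(C)(C)C)C=C | intermediate
9 | methyl acrylate | C=CC(=O)OC | starting material
10 | methyl (4R,5R,6S)‑4‑acetyl‑6‑(tert‑butyldimethylsilyloxy)‑4,5‑dimethyloct‑7‑enoate | COC(=O)CC[C@@](C)(C(C)=O)[C@@H](C)[C@@H](O[Si](C)(C)C(C)(C)C)C=C | intermediate
11 | (4R)‑4‑[(2R,3S)‑3‑(tert‑butyldimethylsilyloxy)pent‑4‑en‑2‑yl]‑4‑methylcyclohexane‑1,3‑dione | O=C1CC(=O)CC[C@]1(C)[C@@H](C)[C@@H](O[Si](C)(C)C(C)(C)C)C=C | intermediate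
12 | (6R)‑6‑[(2R,3S)‑3‑(tert‑butyldimethylsilyloxy)pent‑4‑en‑2‑yl]‑3‑methoxy‑6‑methylcyclohex‑2‑en‑1‑one | COC1=CC(=O)[C@@](C)([C@@H](C)[C@@H](O[Si](C)(C)C(C)(C)C)C=C)CC1 | intermediate
13 | (6R)‑6‑[(2R,3S)‑3‑(tert‑butyldimethylsilyloxy)pent‑4‑en‑2‑yl]‑3‑methoxy‑6‑methyl‑1‑vinylcyclohex‑2‑en‑1‑ol (C1 epimers) | COC1=CC(O)(C=C)[C@@](C)([C@@H](C)[C@@H](O[Si](C)(C)C(C)(C)C)C=C)CC1 | intermediate
14 | (4R)‑4‑[(2R,3S)‑3‑(tert‑butyldimethylsilyloxy)pent‑4‑en‑2‑yl]‑4‑methyl‑3‑vinylcyclohex‑2‑en‑1‑one | C=CC1=CC(=O)CC[C@]1(C)[C@@H](C)[C@@H](O[Si](C)(C)C(C)(C)C)C=C | intermediate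
15 | (4aR,5R,6S)‑6‑(tert‑butyldimethylsilyloxy)‑4a,5‑dimethyl‑4,4a,5,6‑tetrahydronaphthalen‑2(3H)‑one | CC(C)(C)[Si](C)(C)O[C@H]1C=CC2=CC(=O)CC[C@]2(C)[C@H]1C | intermediate
16 | (4aR,5R,6S)‑6‑hydroxy‑4a,5‑dimethyl‑4,4a,5,6‑tetrahydronaphthalen‑2(3H)‑one | O[C@H]1C=CC2=CC(=O)CC[C@]2(C)[C@H]1C | intermediate
17 | (S)‑2‑methylglycidol, [(2S)‑2‑methyloxiran‑2‑yl]methanol | C[C@]1(CO)CO1 | starting material
18 | (R)‑2‑methylbutane‑1,2‑diol | CC[C@@](C)(O)CO | intermediate
19 | (R)‑2‑methyl‑1,2‑bis(triethylsilyloxy)butane | CC[C@@](C)(O[Si](CC)(CC)CC)CO[Si](CC)(CC)CC | intermediate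
20 | (R)‑2‑methyl‑2‑(triethylsilyloxy)butanal | CC[C@@](C)(O[Si](CC)(CC)CC)C=O | intermediate
21 | triethyl 4‑phosphonocrotonate, ethyl (E)‑4‑(diethoxyphosphoryl)but‑2‑enoate | CCOC(=O)/C=C/CP(=O)(OCC)OCC | starting material
22 | ethyl (2E,4E,6R)‑6‑methyl‑6‑(triethylsilyloxy)octa‑2,4‑dienoate | CC[C@@](C)(O[Si](CC)(CC)CC)/C=C/C=C/C(=O)OCC | intermediate
23 | (2E,4E,6R)‑6‑methyl‑6‑(triethylsilyloxy)octa‑2,4‑dienoic acid | CC[C@@](C)(O[Si](CC)(CC)CC)/C=C/C=C/C(=O)O | intermediate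
24 | (1R,2S,8aR)‑1,8a‑dimethyl‑6‑oxo‑1,2,6,7,8,8a‑hexahydronaphthalen‑2‑yl (2E,4E,6R)‑6‑methyl‑6‑(triethylsilyloxy)octa‑2,4‑dienoate | CC[C@@](C)(O[Si](CC)(CC)CC)/C=C/C=C/C(=O)O[C@H]1C=CC2=CC(=O)CC[C@]2(C)[C@H]1C | intermediate
25 | (1R,2S,7R,8aR)‑7‑hydroxy‑1,8a‑dimethyl‑6‑oxo‑1,2,6,7,8,8a‑hexahydronaphthalen‑2‑yl (2E,4E,6R)‑6‑methyl‑6‑(triethylsilyloxy)octa‑2,4‑dienoate | CC[C@@](C)(O[Si](CC)(CC)CC)/C=C/C=C/C(=O)O[C@H]1C=CC2=CC(=O)[C@H](O)C[C@]2(C)[C@H]1C | intermediate
26 | CNP0260852.1, (1R,2S,7R,8aR)‑7‑hydroxy‑1,8a‑dimethyl‑6‑oxo‑1,2,6,7,8,8a‑hexahydronaphthalen‑2‑yl (2E,4E,6R)‑6‑hydroxy‑6‑methylocta‑2,4‑dienoate | CC[C@@](C)(O)/C=C/C=C/C(=O)O[C@H]1C=CC2=CC(=O)[C@H](O)C[C@]2(C)[C@H]1C | target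

**Count**

Total steps: 18. Longest linear sequence: 13 (steps 1–10, 16, 17, 18).

**Steps most likely to fail**

Step 6. What may go wrong: Michael addition through the less substituted enolate at the acetyl methyl with oligomerisation of the acrylate, and erosion of facial selectivity at the tetrasubstituted enolate at 0 °C to room temperature. The fallback separates the two bond formations and fixes the enolate regiochemistry. It sets out from ketone 8, which is converted with TMSCl, NaI and Et3N in MeCN into its more substituted silyl enol ether, (4R,5S)‑5‑(tert‑butyldimethylsilyloxy)‑3,4‑dimethyl‑2‑(trimethylsilyloxy)hepta‑2,6‑diene F1. A Mukaiyama–Michael addition of F1 to 3‑acryloyloxazolidin‑2‑one (Sc(OTf)3, CH2Cl2, −78 °C) should give 3‑[(4R,5R,6S)‑4‑acetyl‑6‑(tert‑butyldimethylsilyloxy)‑4,5‑dimethyloct‑7‑enoyl]oxazolidin‑2‑one F2 through an open transition state at low temperature. Intramolecular Claisen acylation of F2 with KOtBu in THF at 0 °C expels the oxazolidinone and comes back to the route at dione 11.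

Step 8. What may go wrong: no 1,2‑addition at the carbonyl flanked by the quaternary carbon, or competing addition–elimination at the methoxy‑bearing carbon. The fallback uses a slimmer sp nucleophile and adjusts the oxidation level afterwards. It sets out from vinylogous ester 12: HC≡CMgBr with CeCl3 in THF should give (6R)‑6‑[(2R,3S)‑3‑(tert‑butyldimethylsilyloxy)pent‑4‑en‑2‑yl]‑1‑ethynyl‑3‑methoxy‑6‑methylcyclohex‑2‑en‑1‑ol F3, which on treatment with 1 M aq HCl gives (4R)‑4‑[(2R,3S)‑3‑(tert‑butyldimethylsilyloxy)pent‑4‑en‑2‑yl]‑3‑ethynyl‑4‑methylcyclohex‑2‑en‑1‑one F4. Semi‑hydrogenation of the alkyne of F4 (H2, Pd/CaCO3 poisoned with Pb(OAc)2, quinoline) comes back to the route at vinyl enone 14.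

Step 17. What may go wrong: oxygen transfer to the wrong face of the cross‑conjugated enolate, or capture of the enolate and product alkoxide by the sulfonimine formed from the oxidant. The fallback is a Rubottom oxidation on the isolated silyl enol ether under neutral conditions. It sets out from ester 24: LiN(SiMe3)2 and TMSCl in THF at −78 °C give (1R,2S,8aR)‑1,8a‑dimethyl‑6‑(trimethylsilyloxy)‑1,2,8,8a‑tetrahydronaphthalen‑2‑yl (2E,4E,6R)‑6‑methyl‑6‑(triethylsilyloxy)octa‑2,4‑dienoate F5. Oxidation of F5 with dimethyldioxirane in acetone/CH2Cl2 at −78 °C, with epoxidation and silyl shift, should give (1R,2S,7R,8aR)‑1,8a‑dimethyl‑6‑oxo‑7‑(trimethylsilyloxy)‑1,2,6,7,8,8a‑hexahydronaphthalen‑2‑yl (2E,4E,6R)‑6‑methyl‑6‑(triethylsilyloxy)octa‑2,4‑dienoate F6. HF·pyridine removes both silyl groups and comes back to the route at target 26; an axial C3 epimer, if formed, would be equilibrated to the equatorial (3R) alcohol with Et3N.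

**Further compounds**

F1 | step 6 | (4R,5S)‑5‑(tert‑butyldimethylsilyloxy)‑3,4‑dimethyl‑2‑(trimethylsilyloxy)hepta‑2,6‑diene | CC(O[Si](C)(C)C)=C(C)[C@@H](C)[C@@H](O[Si](C)(C)C(C)(C)C)C=C
F2 | step 6 | 3‑[(4R,5R,6S)‑4‑acetyl‑6‑(tert‑butyldimethylsilyloxy)‑4,5‑dimethyloct‑7‑enoyl]oxazolidin‑2‑one | O=C(CC[C@@](C)(C(C)=O)[C@@H](C)[C@@H](O[Si](C)(C)C(C)(C)C)C=C)N1CCOC1=O
F3 | step 8 | (6R)‑6‑[(2R,3S)‑3‑(tert‑butyldimethylsilyloxy)pent‑4‑en‑2‑yl]‑1‑ethynyl‑3‑methoxy‑6‑methylcyclohex‑2‑en‑1‑ol | COC1=CC(O)(C#C)[C@@](C)([C@@H](C)[C@@H](O[Si](C)(C)C(C)(C)C)C=C)CC1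
F4 | step 8 | (4R)‑4‑[(2R,3S)‑3‑(tert‑butyldimethylsilyloxy)pent‑4‑en‑2‑yl]‑3‑ethynyl‑4‑methylcyclohex‑2‑en‑1‑one | C#CC1=CC(=O)CC[C@]1(C)[C@@H](C)[C@@H](O[Si](C)(C)C(C)(C)C)C=C
F5 | step 17 | (1R,2S,8aR)‑1,8a‑dimethyl‑6‑(trimethylsilyloxy)‑1,2,8,8a‑tetrahydronaphthalen‑2‑yl (2E,4E,6R)‑6‑methyl‑6‑(triethylsilyloxy)octa‑2,4‑dienoate | CC[C@@](C)(O[Si](CC)(CC)CC)/C=C/C=C/C(=O)O[C@H]1C=CC2=CC(O[Si](C)(C)C)=CC[C@]2(C)[C@H]1C
F6 | step 17 | (1R,2S,7R,8aR)‑1,8a‑dimethyl‑6‑oxo‑7‑(trimethylsilyloxy)‑1,2,6,7,8,8a‑hexahydronaphthalen‑2‑yl (2E,4E,6R)‑6‑methyl‑6‑(triethylsilyloxy)octa‑2,4‑dienoate | CC[C@@](C)(O[Si](CC)(CC)CC)/C=C/C=C/C(=O)O[C@H]1C=CC2=CC(=O)[C@H](O[Si](C)(C)C)C[C@]2(C)[C@H]1C
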